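The data are simulated with made-up constants; noise was put on by code.

At 8.0 min you read the target in the east, south-east, north-east and north flasks, which differ in what is fed and over how long.

| setting | maple | alder | oak | birch | east | south-east | north-east | north |
|---|---|---|---|---|---|---|---|---|
| starting material | 0.50 mM | 0.25 mM | 0.38 mM | 0.50 mM | 0.50 mM | 0.50 mM | 0.50 mM | 0.50 mM |
| partner | 1.5 equiv | 1.5 equiv | 1.5 equiv | 3 equiv | 1.50 equiv (fed, over 30 s) | 1.50 equiv (fed, over 5.0 min) | 1.50 equiv | 1.50 equiv |
| second substrate | 2 equiv | 2 equiv | 2 equiv | 2 equiv | 2.00 equiv | 2.00 equiv | 2.00 equiv | 2.00 equiv (fed, over 5.0 min) |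
| protic impurity | 0.50 mM | 0.50 mM | 0.50 mM | 0.50 mM | 0.500 mM | 0.500 mM | 0.500 mM | 0.500 mM |
| remark | run made earlier | run made earlier | run made earlier | run made earlier | all else is in the flask from the start; the feed brings no volume worth counting | all else is in the flask from the start; the feed brings no volume worth counting | everything together at the start | all else is in the flask from the start; the feed brings no volume worth counting |
| time |  |  |  |  | 8.0 min | 8.0 min | 8.0 min | 8.0 min |

| run | time / min | target / % |
|---|---|---|
| maple | 0.667 | 34 |
| maple | 1.50 | 20 |
| maple | 3.00 | 18 |
| maple | 5.00 | 13 |
| alder | 1.33 | 21 |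
| alder | 3.00 | 11 |
| alder | 6.00 | 10 |
| alder | 10.0 | 14 |
| oak | 2.50 | 13 |
| oak | 5.00 | 14 |
| oak | 8.00 | 14 |
| oak | 10.0 | 12 |
| birch | 1.33 | 30 |
| birch | 3.00 | 23 |
| birch | 6.00 | 18 |
| birch | 10.0 | 25 |

(standard deviation of a reading: 1.5 percentage points)

1. the flask that comes out highest in amount of target, in percent of the starting material charged, or "all alike" when all lie within 1.5 percentage points (east / south-east / north-east / north / all alike)
2. target at the end, in percent of the starting material charged, east
3. target at the end, in percent of the starting material charged, south-east
4. target at the end, in percent of the starting material charged, north-east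
5. target at the end, in percent of the starting material charged, north



Build the flask up one process at a time. Take the main step first, starting material plus partner: 1.50 equiv of partner covers the charge, which makes starting material the limiting reagent and puts the ceiling at 100 %. Now add the draw-down seen in the maple run, where the target reads 34 % at 0.667 min but 13 % at 5.00 min. Then add whatever else spends partner: at the same starting concentration, birch with 3 equiv reads 18 % and 25 % late, against 13 % for maple with 1.5 equiv. Birch's two late readings, averaged and divided by its equivalents, give 7.17 %. Carry this as the lasting yield per equivalent: late target, in percent of the starting material charged, per equivalent of partner.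

My reckoning for north-east is therefore 10.8 %, with maple's reading of 13 % beside it. The east feed of 30 s and the feeds of 5.0 min are corrections I can't size, since none of the earlier runs feeds anything.

The forecast gives 13 % for east, 12 % for south-east, 13 % for north-east and 16 % for north, and calls north highest, reasoning that “Feeding the second substrate delays the draw-down”. Its north-east stands above mine.

The flasks give 10.9 % for east, 3.72 % for south-east, 14.6 % for north-east and 20.4 % for north, so north is highest.

    second substrate + partner → second product (k = 140 M⁻¹ s⁻¹)
    target ⇌ isomer of the product (K = 2.90, k = 0.0190 s⁻¹)
    starting material + protic impurity → quenched substrate (k = 65.0 M⁻¹ s⁻¹)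
    starting material + partner → target (k = 250 M⁻¹ s⁻¹)
    starting material ⇌ dormant form (K = 2.50, k = 0.00400 s⁻¹)

South-east lies 8.3 percentage points below the forecast. Its lasting yield is 2.48 % per equivalent, while north-east gives 9.73 % against the carried 7.17 %, and north gives 13.6 %. Now take the neighbour of north with c(protic impurity) raised to 2.0 mM, which is 4.00 equiv to starting material. Its partner charge is unchanged, and it reads 13.9 %, a lasting yield of 9.27 % per equivalent.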